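**Plan**

- Ring B (C1 carries the carbonyl bound to the ring C oxygen, C2–OH, C3–H, C4–O-acyl, C5–H, C6–CH3) has a free hydroxyl, a second oxygen meta to it and C3–H between them. This is the pattern a vinylketene (C1, C2, C5, C6) and an ynol ether (C3, C4) give on benzannulation.
- Retrosynthesis: the ester between ring A and O–C4 of ring B is cut first. Ring B is then cut at C1–C2, C2–C3, C4–C5 and C5–C6, leaving a diazo enone already esterified to ring C, and tert-butoxyethyne.
- Forward: the ring C phenol (from orsellinic acid) is acylated with (E)-3-methyl-4-oxopent-2-enoic acid and the methyl ketone is converted to the diazo ketone. Ring B is then grown on that ester by Wolff rearrangement, (2+2) cycloaddition, four-electron opening and six-electron closure.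
- The tert-butyl ether at C4 is then cleaved, the benzyl-protected ring A acid is attached there, and one hydrogenolysis frees two phenols and the acid.
- Stereochemistry: the target has no stereocentre. The E alkene of the enoate comes from a Wittig reaction and disappears when ring B becomes aromatic.

Key step: step 11

**Remarks on the chemistry**

- A tert-butyl ynol ether is the alkyne partner because a terminal ynolate tends to be silylated on carbon, so the parent silyloxyethyne is not reliably accessible.
- The enoate is made E because a Z ester would lie next to the ketene and could close to a 2-pyranone, and would also invite intramolecular Claisen chemistry in step 8.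
- Compounds marked "starting material" are taken to be commercial.

**Route**

Step 1
Reactants: 1 orsellinic acid (2,4-dihydroxy-6-methylbenzoic acid); 2 benzyl bromide
Product: 3 benzyl 2,4-dihydroxy-6-methylbenzoate
Conditions: BnBr (1.05 equiv), KHCO3, DMF, rt
Reagents that add atoms: benzyl bromide (2), BrCc1ccccc1
Why: Carboxylate O-alkylation (SN2) under hydrogencarbonate, a base too weak to engage the phenols, should esterify only the acid, and room temperature avoids decarboxylation of the orsellinate.

Step 2
Reactants: 3 benzyl 2,4-dihydroxy-6-methylbenzoate; 4 allyl bromide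
Product: 5 benzyl 2-hydroxy-6-methyl-4-(prop-2-en-1-yloxy)benzoate
Conditions: allyl bromide (1.05 equiv), K2CO3, acetone, rt
Reagents that add atoms: allyl bromide (4), C=CCBr
Why: Williamson ether synthesis should select the 4-hydroxyl, because the 2-hydroxyl is held in a hydrogen bond to the ester carbonyl and is the weaker acid.

Step 3
Reactants: 5 benzyl 2-hydroxy-6-methyl-4-(prop-2-en-1-yloxy)benzoate; 6 iodomethane
Product: 7 benzyl 2-methoxy-6-methyl-4-(prop-2-en-1-yloxy)benzoate
Conditions: MeI (3 equiv), K2CO3, DMF, 50 °C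
Reagents that add atoms: iodomethane (6), CI
Why: Williamson methylation of the chelated phenol needs only excess MeI and mild heating in DMF, which the benzyl ester and the allyl ether tolerate.

Step 4
Reactants: 7 benzyl 2-methoxy-6-methyl-4-(prop-2-en-1-yloxy)benzoate
Product: 8 benzyl 4-hydroxy-2-methoxy-6-methylbenzoate
Conditions: Pd(PPh3)4 (2 mol %), morpholine (3 equiv), THF, rt
Reagents that add atoms: none
Why: Tsuji–Trost deallylation, in which the zerovalent palladium complex ionizes the aryl allyl ether to a pi-allyl complex that morpholine captures, should leave the benzyl ester and the methyl ether untouched.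

Step 5
Reactants: 9 butane-2,3-dione; 10 tert-butyl (triphenylphosphoranylidene)acetate
Product: 11 tert-butyl (E)-3-methyl-4-oxopent-2-enoate
Conditions: 9 (3 equiv), CH2Cl2, rt
Reagents that add atoms: tert-butyl (triphenylphosphoranylidene)acetate (10), CC(C)(C)OC(=O)C=P(c1ccccc1)(c1ccccc1)c1ccccc1
Why: Wittig olefination of a 1,2-diketone with a stabilized ylide should take place once and place the ester trans to the acetyl group (E), excess diketone suppressing double olefination.

Step 6
Reactants: 11 tert-butyl (E)-3-methyl-4-oxopent-2-enoate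
Product: 12 (E)-3-methyl-4-oxopent-2-enoic acid
Conditions: CF3CO2H/CH2Cl2 (1:3), rt
Reagents that add atoms: none
Why: Acidolysis of the tert-butyl ester by alkyl–oxygen cleavage (loss of isobutene) should free the acid without touching the enone, and the E geometry prevents lactol formation.

Step 7
Reactants: 8 benzyl 4-hydroxy-2-methoxy-6-methylbenzoate; 12 (E)-3-methyl-4-oxopent-2-enoic acid
Product: 13 benzyl 2-methoxy-6-methyl-4-{[(2E)-3-methyl-4-oxopent-2-enoyl]oxy}benzoate
Conditions: DCC (1.1 equiv), DMAP (10 mol %), CH2Cl2, 0 °C to rt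
Reagents that add atoms: none
Why: Steglich esterification (carbodiimide activation, DMAP acyl transfer) should join the unhindered acid to the only free hydroxyl of 8.

Step 8
Reactants: 13 benzyl 2-methoxy-6-methyl-4-{[(2E)-3-methyl-4-oxopent-2-enoyl]oxy}benzoate; 14 4-acetamidobenzenesulfonyl azide
Product: 16 benzyl 4-{[(2E)-5-diazo-3-methyl-4-oxopent-2-enoyl]oxy}-2-methoxy-6-methylbenzoate, via trifluoroacetyl diketone 15 (not isolated)
Conditions: LiN(SiMe3)2 (1.1 equiv), THF, −78 °C; CF3CO2CH2CF3 (1.2 equiv), −78 °C; aq. HCl; then 14 (1.5 equiv), Et3N (1.5 equiv), H2O (1 equiv), MeCN, rt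
Reagents that add atoms: 4-acetamidobenzenesulfonyl azide (14), CC(=O)Nc1ccc(cc1)S(=O)(=O)N=[N+]=[N-]
Why: Detrifluoroacetylative diazo transfer (a Regitz-type transfer to a ketone activated by Claisen trifluoroacetylation of its kinetic methyl enolate) should give the alpha-diazo enone without diazomethane, which would add to the electron-poor alkene; the low temperature and the hindered bases should spare the aryl ester, and the E alkene keeps the enolate away from it.

Step 9
Reactants: 17 trichloroethylene; 18 potassium tert-butoxide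
Product: 20 (E)-1-tert-butoxy-1,2-dichloroethene, via dichloroethyne 19 (not isolated)
Conditions: KOtBu (1.0 equiv), THF, −40 °C to rt
Reagents that add atoms: potassium tert-butoxide (18), CC(C)(C)[O-].[K+]
Why: In the dichlorovinyl ether route to ynol ethers the alkoxide dehydrochlorinates trichloroethylene to dichloroethyne, which is kept in solution and should take up tert-butanol by anti addition to give the E ether.

Step 10
Reactants: 20 (E)-1-tert-butoxy-1,2-dichloroethene
Product: 23 tert-butoxyethyne, via chloroalkyne 21 (not isolated), via lithium acetylide 22 (not isolated)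
Conditions: n-butyllithium (2.2 equiv), Et2O, −78 to −40 °C; H2O, −78 °C; cold distillation under reduced pressure
Reagents that add atoms: none
Why: Elimination of HCl by the first equivalent of base, chlorine–lithium exchange by the second and protonation at low temperature should give the terminal ynol ether, which is kept cold because it is prone to retro-ene loss of isobutene on warming.

Step 11
Reactants: 16 benzyl 4-{[(2E)-5-diazo-3-methyl-4-oxopent-2-enoyl]oxy}-2-methoxy-6-methylbenzoate; 23 tert-butoxyethyne
Product: 28 benzyl 4-[(4-tert-butoxy-2-hydroxy-6-methylbenzoyl)oxy]-2-methoxy-6-methylbenzoate, via vinylketene 24 (not isolated), via cyclobutenone 25 (not isolated), via dienylketene 26 (not isolated), via cyclohexadienone 27 (not isolated)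
Conditions: 23 (3 equiv), hν (Pyrex filter, >300 nm), ClCH2CH2Cl, rt; evaporate excess 23; toluene, 80 °C
Reagents that add atoms: none
Why: Irradiation above 300 nm, where the diazo enone absorbs but the aryl esters do not, expels N2 from 16 and shifts the alkenyl carbon to the former diazo carbon (Wolff rearrangement, bond C5–C6 of ring B) to give vinylketene 24, whose carbonyl carbon is attacked by the nucleophilic CH terminus of the ynol ether so that a (2+2) cycloaddition forms bonds C2–C3 and C4–C5 and closes the four-membered ring of 25. On warming, 25 opens reversibly by a conrotatory four-electron electrocyclic reaction to dienylketene 26, ring B is closed by a disrotatory six-electron electrocyclization (bond C1–C2, the ketene carbon joining the ester-bearing alkene terminus), and dienone 27 enolizes to the phenol. The closest known reaction type is the Danheiser benzannulation in its second-generation form, in which an alpha-diazo enone is photolysed in the presence of a heteroatom-substituted alkyne. No stereocentre has to be controlled, since the sp3 carbons of 25 and 27 are formed racemic and become aromatic, and the alkene geometry is lost at the same point. The step needs regiocontrol in the (2+2) event, which the polarization of the ynol ether secures (oxygen ends at C4 meta to the new hydroxyl, hydrogen at C3), and it needs the ketene to react with the alkyne and not with its own ester, which the E geometry secures because the ester carbonyl cannot reach the ketene for closure to a 2-pyranone. The new C2 hydroxyl is hydrogen bonded to the C1 ester and so should resist acylation by remaining ketene, and excess 23 is stripped off before heating so that its retro-ene fragmentation does not interfere.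

Step 12
Reactants: 28 benzyl 4-[(4-tert-butoxy-2-hydroxy-6-methylbenzoyl)oxy]-2-methoxy-6-methylbenzoate
Product: 29 benzyl 4-[(2,4-dihydroxy-6-methylbenzoyl)oxy]-2-methoxy-6-methylbenzoate
Conditions: CF3CO2H/CH2Cl2 (1:4), 0 °C to rt, argon stream
Reagents that add atoms: none
Why: Acidolysis of the aryl tert-butyl ether (ionization to the tert-butyl cation, swept out as isobutene) should be fast under conditions that benzyl esters, aryl esters and the aryl methyl ether survive.

Step 13
Reactants: 3 benzyl 2,4-dihydroxy-6-methylbenzoate; 2 benzyl bromide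
Product: 30 benzyl 2,4-bis(benzyloxy)-6-methylbenzoate
Conditions: BnBr (2.5 equiv), K2CO3, DMF, 60 °C
Reagents that add atoms: benzyl bromide (2), BrCc1ccccc1
Why: Williamson benzylation with excess halide and heating should alkylate both phenols, including the chelated 2-hydroxyl.

Step 14
Reactants: 30 benzyl 2,4-bis(benzyloxy)-6-methylbenzoate; 31 potassium hydroxide
Product: 32 2,4-bis(benzyloxy)-6-methylbenzoic acid
Conditions: KOH (5 equiv), DMSO/H2O, 90 °C; then aq. HCl
Reagents that add atoms: potassium hydroxide (31), [K+].[OH-]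
Why: Saponification of the doubly ortho-substituted ester needs hot hydroxide in aqueous DMSO, conditions that aryl benzyl ethers tolerate.

Step 15
Reactants: 29 benzyl 4-[(2,4-dihydroxy-6-methylbenzoyl)oxy]-2-methoxy-6-methylbenzoate; 32 2,4-bis(benzyloxy)-6-methylbenzoic acid
Product: 34 benzyl 4-[(4-{[2,4-bis(benzyloxy)-6-methylbenzoyl]oxy}-2-hydroxy-6-methylbenzoyl)oxy]-2-methoxy-6-methylbenzoate, via mixed anhydride 33 (not isolated)
Conditions: 32 (1.1 equiv), (CF3CO)2O (1.5 equiv), toluene, rt
Reagents that add atoms: none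
Why: Depside coupling by the trifluoroacetic anhydride method should turn the hindered, electron-rich acid into an acylium-like mixed anhydride that acylates the free 4-hydroxyl of ring B, while the 2-hydroxyl is hydrogen bonded to its ortho ester and stays free.

Step 16
Reactants: 34 benzyl 4-[(4-{[2,4-bis(benzyloxy)-6-methylbenzoyl]oxy}-2-hydroxy-6-methylbenzoyl)oxy]-2-methoxy-6-methylbenzoate
Product: 35 4-({4-[(2,4-dihydroxy-6-methylbenzoyl)oxy]-2-hydroxy-6-methylbenzoyl}oxy)-2-methoxy-6-methylbenzoic acid (CNP0283563.0)
Conditions: H2 (1 atm), Pd/C (palladium on carbon, 10%), EtOAc, rt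
Reagents that add atoms: none
Why: Hydrogenolysis should cleave the two benzyl ethers and the benzyl ester as toluene and leave both aryl ester links, which hold no benzylic C–O bond, in place.

**Compound list**

1 | orsellinic acid (2,4-dihydroxy-6-methylbenzoic acid) | Cc1cc(O)cc(O)c1C(=O)O | starting material
2 | benzyl bromide | BrCc1ccccc1 | starting material
3 | benzyl 2,4-dihydroxy-6-methylbenzoate | Cc1cc(O)cc(O)c1C(=O)OCc1ccccc1 | intermediate
4 | allyl bromide | C=CCBr | starting material
5 | benzyl 2-hydroxy-6-methyl-4-(prop-2-en-1-yloxy)benzoate | C=CCOc1cc(C)c(C(=O)OCc2ccccc2)c(O)c1 | intermediate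
6 | iodomethane | CI | starting material
7 | benzyl 2-methoxy-6-methyl-4-(prop-2-en-1-yloxy)benzoate | C=CCOc1cc(C)c(C(=O)OCc2ccccc2)c(OC)c1 | intermediate
8 | benzyl 4-hydroxy-2-methoxy-6-methylbenzoate | COc1cc(O)cc(C)c1C(=O)OCc1ccccc1 | intermediate
9 | butane-2,3-dione | CC(=O)C(C)=O | starting material
10 | tert-butyl (triphenylphosphoranylidene)acetate | CC(C)(C)OC(=O)C=P(c1ccccc1)(c1ccccc1)c1ccccc1 | starting material
11 | tert-butyl (E)-3-methyl-4-oxopent-2-enoate | CC(=O)/C(C)=C/C(=O)OC(C)(C)C | intermediate
12 | (E)-3-methyl-4-oxopent-2-enoic acid | CC(=O)/C(C)=C/C(=O)O | intermediate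
13 | benzyl 2-methoxy-6-methyl-4-{[(2E)-3-methyl-4-oxopent-2-enoyl]oxy}benzoate | CC(=O)/C(C)=C/C(=O)Oc1cc(C)c(C(=O)OCc2ccccc2)c(OC)c1 | intermediate
14 | 4-acetamidobenzenesulfonyl azide | CC(=O)Nc1ccc(cc1)S(=O)(=O)N=[N+]=[N-] | starting material
15 | benzyl 2-methoxy-6-methyl-4-{[(2E)-7,7,7-trifluoro-3-methyl-4,6-dioxohept-2-enoyl]oxy}benzoate | O=C(CC(=O)/C(C)=C/C(=O)Oc1cc(C)c(C(=O)OCc2ccccc2)c(OC)c1)C(F)(F)F | intermediate
16 | benzyl 4-{[(2E)-5-diazo-3-methyl-4-oxopent-2-enoyl]oxy}-2-methoxy-6-methylbenzoate | [N-]=[N+]=CC(=O)/C(C)=C/C(=O)Oc1cc(C)c(C(=O)OCc2ccccc2)c(OC)c1 | intermediate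
17 | trichloroethylene | ClC=C(Cl)Cl | starting material
18 | potassium tert-butoxide | CC(C)(C)[O-].[K+] | starting material
19 | dichloroethyne | ClC#CCl | intermediate
20 | (E)-1-tert-butoxy-1,2-dichloroethene | Cl/C=C(/Cl)OC(C)(C)C | intermediate
21 | 1-tert-butoxy-2-chloroethyne | ClC#COC(C)(C)C | intermediate
22 | (tert-butoxyethynyl)lithium | [Li]C#COC(C)(C)C | intermediate
23 | tert-butoxyethyne | C#COC(C)(C)C | intermediate
24 | benzyl 2-methoxy-6-methyl-4-{[(2E)-3-methyl-5-oxopenta-2,4-dienoyl]oxy}benzoate (vinylketene) | O=C=C/C(C)=C/C(=O)Oc1cc(C)c(C(=O)OCc2ccccc2)c(OC)c1 | intermediate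
25 | benzyl 4-{[(2E)-3-(2-tert-butoxy-4-oxocyclobut-2-en-1-yl)but-2-enoyl]oxy}-2-methoxy-6-methylbenzoate (racemic) | O=C1C=C(OC(C)(C)C)C1/C(C)=C/C(=O)Oc1cc(C)c(C(=O)OCc2ccccc2)c(OC)c1 | intermediate
26 | benzyl 4-{[(2E,4E)-5-tert-butoxy-3-methyl-7-oxohepta-2,4,6-trienoyl]oxy}-2-methoxy-6-methylbenzoate (dienylketene) | O=C=C/C(OC(C)(C)C)=C\C(C)=C\C(=O)Oc1cc(C)c(C(=O)OCc2ccccc2)c(OC)c1 | intermediate
27 | benzyl 4-{[(4-tert-butoxy-2-methyl-6-oxocyclohexa-2,4-dien-1-yl)carbonyl]oxy}-2-methoxy-6-methylbenzoate (racemic) | O=C1C=C(OC(C)(C)C)C=C(C)C1C(=O)Oc1cc(C)c(C(=O)OCc2ccccc2)c(OC)c1 | intermediate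
28 | benzyl 4-[(4-tert-butoxy-2-hydroxy-6-methylbenzoyl)oxy]-2-methoxy-6-methylbenzoate | COc1cc(OC(=O)c2c(C)cc(OC(C)(C)C)cc2O)cc(C)c1C(=O)OCc1ccccc1 | intermediate
29 | benzyl 4-[(2,4-dihydroxy-6-methylbenzoyl)oxy]-2-methoxy-6-methylbenzoate | COc1cc(OC(=O)c2c(C)cc(O)cc2O)cc(C)c1C(=O)OCc1ccccc1 | intermediate
30 | benzyl 2,4-bis(benzyloxy)-6-methylbenzoate | Cc1cc(OCc2ccccc2)cc(OCc2ccccc2)c1C(=O)OCc1ccccc1 | intermediate
31 | potassium hydroxide | [K+].[OH-] | starting material
32 | 2,4-bis(benzyloxy)-6-methylbenzoic acid | Cc1cc(OCc2ccccc2)cc(OCc2ccccc2)c1C(=O)O | intermediate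
33 | 2,4-bis(benzyloxy)-6-methylbenzoic trifluoroacetic anhydride | Cc1cc(OCc2ccccc2)cc(OCc2ccccc2)c1C(=O)OC(=O)C(F)(F)F | intermediate
34 | benzyl 4-[(4-{[2,4-bis(benzyloxy)-6-methylbenzoyl]oxy}-2-hydroxy-6-methylbenzoyl)oxy]-2-methoxy-6-methylbenzoate | COc1cc(OC(=O)c2c(C)cc(OC(=O)c3c(C)cc(OCc4ccccc4)cc3OCc3ccccc3)cc2O)cc(C)c1C(=O)OCc1ccccc1 | intermediate
35 | 4-({4-[(2,4-dihydroxy-6-methylbenzoyl)oxy]-2-hydroxy-6-methylbenzoyl}oxy)-2-methoxy-6-methylbenzoic acid | COc1cc(OC(=O)c2c(C)cc(OC(=O)c3c(C)cc(O)cc3O)cc2O)cc(C)c1C(=O)O | target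

**Step count and risks**

Total step count: 16. Longest linear sequence: 10 steps (steps 1, 2, 3, 4, 7, 8, 11, 12, 15, 16).

Most likely to fail, in order:

1. Step 11. What may go wrong:
   - photoisomerization of the enoate alkene to Z, after which the vinylketene closes onto its own ester carbonyl;
   - photo-Fries migration of an aryl ester if short-wavelength light leaks through;
   - retro-ene decay of the ynol ether before the (2+2) step;
   - capture of the ketene by the product phenol.

   Fallback (classical depside assembly, from 1 and 8, returning at 29): orsellinic acid 1 would be allylated three times (allyl bromide, K2CO3, DMF) to allyl 2,4-bis(allyloxy)-6-methylbenzoate F1. Saponification with KOH in aqueous DMSO would give 2,4-bis(allyloxy)-6-methylbenzoic acid F2. Activation with (CF3CO)2O in toluene as 2,4-bis(allyloxy)-6-methylbenzoic trifluoroacetic anhydride F3 and coupling with phenol 8 would give benzyl 4-{[2,4-bis(allyloxy)-6-methylbenzoyl]oxy}-2-methoxy-6-methylbenzoate F4. Removal of both allyl ethers with Pd(PPh3)4 and morpholine in THF would give 29.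

2. Step 8. What may go wrong:
   - cleavage of the aryl ester by lithium trifluoroethoxide or by triethylamine and water during the transfer;
   - deprotonation at the allylic methyl followed by Michael oligomerization of the electron-poor alkene.

   Fallback (diazo group installed before the aryl ester, from 12, returning at 16): acid 12 would be esterified with 2-(trimethylsilyl)ethanol (DCC, DMAP) to 2-(trimethylsilyl)ethyl (E)-3-methyl-4-oxopent-2-enoate F5. The same trifluoroacetylation would give 2-(trimethylsilyl)ethyl (E)-7,7,7-trifluoro-3-methyl-4,6-dioxohept-2-enoate F6, and diazo transfer would give 2-(trimethylsilyl)ethyl (E)-5-diazo-3-methyl-4-oxopent-2-enoate F7. Bu4NF in THF at 0 °C would release (E)-5-diazo-3-methyl-4-oxopent-2-enoic acid F8, handled as its tetrabutylammonium salt. Steglich coupling of F8 with 8 would give 16 without exposing the aryl ester to base.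

3. Step 10. What may go wrong:
   - loss of the volatile ynol ether during isolation;
   - retro-ene fragmentation to ketene and isobutene during distillation or storage.

   Fallback (a higher-boiling C-silylated ynol ether, from 20, returning at 29): the lithium acetylide 22 made from 20 would be quenched with Me3SiCl instead of water to give tert-butoxy(trimethylsilyl)ethyne F9, which can be concentrated and distilled under reduced pressure. Photolysis of 16 with F9 and heating as in step 11 would pass from vinylketene 24 through the C-silylated cyclobutenone F10, the C-silylated dienylketene F11 and the C-silylated cyclohexadienone F12 to the 3-(trimethylsilyl) phenol F13 (28 with Me3Si at C3 of ring B). CF3CO2H in CH2Cl2 would then cleave the tert-butyl ether and, by ipso protonation between the two oxygens, the aryl–silicon bond, giving 29.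

**Further compounds**

F1 | step 11 | allyl 2,4-bis(allyloxy)-6-methylbenzoate | C=CCOC(=O)c1c(C)cc(OCC=C)cc1OCC=C
F2 | step 11 | 2,4-bis(allyloxy)-6-methylbenzoic acid | C=CCOc1cc(C)c(C(=O)O)c(OCC=C)c1
F3 | step 11 | 2,4-bis(allyloxy)-6-methylbenzoic trifluoroacetic anhydride | C=CCOc1cc(C)c(C(=O)OC(=O)C(F)(F)F)c(OCC=C)c1
F4 | step 11 | benzyl 4-{[2,4-bis(allyloxy)-6-methylbenzoyl]oxy}-2-methoxy-6-methylbenzoate | COc1cc(OC(=O)c2c(C)cc(OCC=C)cc2OCC=C)cc(C)c1C(=O)OCc1ccccc1
F5 | step 8 | 2-(trimethylsilyl)ethyl (E)-3-methyl-4-oxopent-2-enoate | CC(=O)/C(C)=C/C(=O)OCC[Si](C)(C)C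
F6 | step 8 | 2-(trimethylsilyl)ethyl (E)-7,7,7-trifluoro-3-methyl-4,6-dioxohept-2-enoate | O=C(CC(=O)/C(C)=C/C(=O)OCC[Si](C)(C)C)C(F)(F)F
F7 | step 8 | 2-(trimethylsilyl)ethyl (E)-5-diazo-3-methyl-4-oxopent-2-enoate | [N-]=[N+]=CC(=O)/C(C)=C/C(=O)OCC[Si](C)(C)C
F8 | step 8 | (E)-5-diazo-3-methyl-4-oxopent-2-enoic acid | [N-]=[N+]=CC(=O)/C(C)=C/C(=O)O
F9 | step 10 | tert-butoxy(trimethylsilyl)ethyne | CC(C)(C)OC#C[Si](C)(C)C
F10 | step 10 | benzyl 4-{[(2E)-3-[2-tert-butoxy-4-oxo-3-(trimethylsilyl)cyclobut-2-en-1-yl]but-2-enoyl]oxy}-2-methoxy-6-methylbenzoate (racemic) | O=C1C([Si](C)(C)C)=C(OC(C)(C)C)C1/C(C)=C/C(=O)Oc1cc(C)c(C(=O)OCc2ccccc2)c(OC)c1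
F11 | step 10 | benzyl 4-{[(2E,4E)-5-tert-butoxy-3-methyl-7-oxo-6-(trimethylsilyl)hepta-2,4,6-trienoyl]oxy}-2-methoxy-6-methylbenzoate | O=C=C([Si](C)(C)C)/C(OC(C)(C)C)=C\C(C)=C\C(=O)Oc1cc(C)c(C(=O)OCc2ccccc2)c(OC)c1
F12 | step 10 | benzyl 4-({[4-tert-butoxy-2-methyl-6-oxo-5-(trimethylsilyl)cyclohexa-2,4-dien-1-yl]carbonyl}oxy)-2-methoxy-6-methylbenzoate (racemic) | O=C1C([Si](C)(C)C)=C(OC(C)(C)C)C=C(C)C1C(=O)Oc1cc(C)c(C(=O)OCc2ccccc2)c(OC)c1
F13 | step 10 | benzyl 4-{[4-tert-butoxy-2-hydroxy-6-methyl-3-(trimethylsilyl)benzoyl]oxy}-2-methoxy-6-methylbenzoate | COc1cc(OC(=O)c2c(C)cc(OC(C)(C)C)c([Si](C)(C)C)c2O)cc(C)c1C(=O)OCc1ccccc1
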